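**Retrosynthetic overview**
1. The target is the methyl ester of a linear tridepside of three orsellinate units: ring C (methyl benzoate ring), ring B (central) and ring A (terminal dihydroxy ring). The two aryl ester C–O bonds are cut to give methyl orsellinate and two equivalents of a benzyl-protected orsellinoyl chloride.
2. The strategy rests on ring C: the C6 methyl and the C1 methoxycarbonyl are ortho neighbours, and C1 is flanked on its other side by the C2 oxygen. Both carbon substituents are therefore placed on 3,5-bis(methoxymethoxy)benzyne in one pot (C6–CH3 first, then C1–C7).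
3. The aryne precursor, 1-chloro-3,5-bis(methoxymethoxy)benzene, is one step from 5-chlororesorcinol. The acyl donor comes from orcinol by formylation, benzylation, Pinnick oxidation and chlorination.
4. No ring is formed in the route; all three benzene rings are bought. Assembly order: ring C, then ring B onto O4 of ring C, then ring A onto O4 of ring B, each acylation followed by hydrogenolysis.

Key step: step 2

Remark: the target has no stereocentre, so no stereocontrol is required.

**Step 1**
Reactants: 1 5-chlororesorcinol, 2 chloromethyl methyl ether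
Product: 3 1-chloro-3,5-bis(methoxymethoxy)benzene
Conditions: NaH, DMF, 0 °C; then MOMCl, 0 °C to rt
Reagents that add atoms: chloromethyl methyl ether 2 (COCCl)
Why: Williamson-type O-alkylation of the sodium bis-phenoxide by the reactive α-chloro ether should give the bis-acetal cleanly, the aryl chloride being inert.

**Step 2**
Reactants: 3 1-chloro-3,5-bis(methoxymethoxy)benzene, 4 methylmagnesium bromide, 5 methyl chloroformate
Product: 9 methyl 2,4-bis(methoxymethoxy)-6-methylbenzoate, via aryllithium 6 (not isolated), via aryne 7 (not isolated), via arylmagnesium bromide 8 (not isolated)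
Conditions: LiTMP (from 2,2,6,6-tetramethylpiperidine + n-BuLi), THF, −78 °C; MeMgBr, −78 °C to rt; then cannulated into ClCO2Me (excess), THF, −78 °C to rt
Reagents that add atoms: methylmagnesium bromide 4 (C[Mg]Br), methyl chloroformate 5 (COC(=O)Cl)
Why: The hindered amide base metalates 3 between chlorine and an acetal oxygen to give 6, and on warming 6 loses LiCl to give 3,5-bis(methoxymethoxy)benzyne 7; metalation between the two acetal oxygens has no leaving group beside it and is reversed through the amine, so it should drain into the productive site. Methylmagnesium bromide adds across the strained triple bond with methyl going to the carbon that carried chlorine, remote from the flanking acetal oxygen, because the carbon–magnesium bond then forms beside that inductively withdrawing and chelating oxygen; this forms the C6–CH3 bond and gives 8. Inverse quench of 8 into excess methyl chloroformate forms the C1–C7 bond, and the resulting ester, shielded by two ortho substituents, should resist further Grignard addition. The closest known reaction type is the carbomagnesiation of 3-alkoxyarynes generated from ortho-metalated haloarenes, followed by electrophilic trapping of the ortho-alkoxy arylmagnesium. No ring is closed and no stereocentre is formed. The selectivity needed is regiochemical (methyl meta, metal ortho to the flanking oxygen); it is secured by the C3 oxygen of the aryne, and the mirror symmetry of 3 makes the two possible arynes identical.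

**Step 3**
Reactants: 9 methyl 2,4-bis(methoxymethoxy)-6-methylbenzoate
Product: 10 methyl orsellinate (methyl 2,4-dihydroxy-6-methylbenzoate)
Conditions: HCl, MeOH, 40 °C
Reagents that add atoms: none
Why: Acid-catalysed acetal exchange with methanol should remove both methoxymethyl groups as dimethoxymethane, while the methyl ester is degenerate toward methanolysis.

**Step 4**
Reactants: 11 orcinol
Product: 13 2,4-dihydroxy-6-methylbenzaldehyde, via iminium chloride 12 (not isolated)
Conditions: POCl3, DMF, 0 °C to rt; then H2O, aq. NaOAc, 50 °C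
Reagents that add atoms: N,N-dimethylformamide (CN(C)C=O), water (O)
Why: Vilsmeier–Haack formylation should take place para to one hydroxyl and ortho to the other rather than at the crowded carbon between the two hydroxyls, and hydrolysis of iminium salt 12 releases the aldehyde.

**Step 5**
Reactants: 13 2,4-dihydroxy-6-methylbenzaldehyde
Product: 14 2,4-bis(benzyloxy)-6-methylbenzaldehyde
Conditions: BnBr, K2CO3, DMF, 60 °C
Reagents that add atoms: benzyl bromide (BrCc1ccccc1)
Why: Williamson etherification with excess benzyl bromide and heating should alkylate both phenols, including the slower, hydrogen-bonded 2-OH.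

**Step 6**
Reactants: 14 2,4-bis(benzyloxy)-6-methylbenzaldehyde
Product: 15 2,4-bis(benzyloxy)-6-methylbenzoic acid
Conditions: NaClO2, NaH2PO4, 2-methyl-2-butene, t-BuOH/THF/H2O, rt
Reagents that add atoms: sodium chlorite NaClO2 ([Na+].[O-]Cl=O)
Why: Pinnick oxidation converts the aldehyde into the acid under mildly acidic conditions that spare the benzyl ethers, and excess 2-methyl-2-butene scavenges hypochlorous acid before it can chlorinate the electron-rich ring.

**Step 7**
Reactants: 15 2,4-bis(benzyloxy)-6-methylbenzoic acid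
Product: 16 2,4-bis(benzyloxy)-6-methylbenzoyl chloride
Conditions: (COCl)2, DMF (cat.), CH2Cl2, 0 °C to rt; evaporation, used crude
Reagents that add atoms: oxalyl chloride (O=C(Cl)C(=O)Cl)
Why: Acid chloride formation through the catalytic Vilsmeier chloride proceeds at low temperature with only gaseous co-products, which suits this hindered, electron-rich acid.

**Step 8**
Reactants: 10 methyl orsellinate, 16 2,4-bis(benzyloxy)-6-methylbenzoyl chloride
Product: 17 methyl 4-{[2,4-bis(benzyloxy)-6-methylbenzoyl]oxy}-2-hydroxy-6-methylbenzoate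
Conditions: Et3N, DMAP (cat.), CH2Cl2, 0 °C to rt
Reagents that add atoms: 2,4-bis(benzyloxy)-6-methylbenzoyl chloride 16 (Cc1cc(OCc2ccccc2)cc(OCc2ccccc2)c1C(=O)Cl)
Why: In this DMAP-catalysed esterification the 4-OH is the free, more acidic phenol, whereas the 2-OH is hydrogen-bonded to the ester carbonyl and crowded by it, so the hindered aroyl chloride should acylate O4 only.

**Step 9**
Reactants: 17 methyl 4-{[2,4-bis(benzyloxy)-6-methylbenzoyl]oxy}-2-hydroxy-6-methylbenzoate
Product: 18 methyl 4-[(2,4-dihydroxy-6-methylbenzoyl)oxy]-2-hydroxy-6-methylbenzoate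
Conditions: H2 (1 atm), Pd/C, EtOAc, rt
Reagents that add atoms: none
Why: Heterogeneous hydrogenolysis cleaves both benzyl aryl ethers while the aryl ester and methyl ester are inert, and the non-alcoholic solvent excludes transesterification.

**Step 10**
Reactants: 18 methyl 4-[(2,4-dihydroxy-6-methylbenzoyl)oxy]-2-hydroxy-6-methylbenzoate, 16 2,4-bis(benzyloxy)-6-methylbenzoyl chloride
Product: 19 methyl 4-{[4-({2,4-bis(benzyloxy)-6-methylbenzoyl}oxy)-2-hydroxy-6-methylbenzoyl]oxy}-2-hydroxy-6-methylbenzoate
Conditions: Et3N (1.1 equiv), DMAP (cat.), THF/CH2Cl2, 0 °C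
Reagents that add atoms: 2,4-bis(benzyloxy)-6-methylbenzoyl chloride 16 (Cc1cc(OCc2ccccc2)cc(OCc2ccccc2)c1C(=O)Cl)
Why: Of the three phenols in 18 only the ring B 4-OH is not hydrogen-bonded to an ortho carbonyl, so as the most acidic and least hindered hydroxyl it should be the one esterified by one equivalent of the hindered acid chloride (DMAP-catalysed esterification).

**Step 11**
Reactants: 19 methyl 4-{[4-({2,4-bis(benzyloxy)-6-methylbenzoyl}oxy)-2-hydroxy-6-methylbenzoyl]oxy}-2-hydroxy-6-methylbenzoate
Product: 20 methyl 4-{[4-({2,4-dihydroxy-6-methylbenzoyl}oxy)-2-hydroxy-6-methylbenzoyl]oxy}-2-hydroxy-6-methylbenzoate (CNP0212402.0)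
Conditions: H2 (1 atm), Pd/C, EtOAc/THF, rt
Reagents that add atoms: none
Why: Hydrogenolysis of the two benzyl ethers of ring A under neutral conditions should release the target without touching either depside ester or the methyl ester.

**Compound list**
1 | 5-chlororesorcinol (5-chlorobenzene-1,3-diol) | Oc1cc(O)cc(Cl)c1 | starting material
2 | chloromethyl methyl ether | COCCl | starting material
3 | 1-chloro-3,5-bis(methoxymethoxy)benzene | COCOc1cc(Cl)cc(OCOC)c1 | intermediate
4 | methylmagnesium bromide | C[Mg]Br | starting material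
5 | methyl chloroformate | COC(=O)Cl | starting material
6 | [2-chloro-4,6-bis(methoxymethoxy)phenyl]lithium | [Li]c1c(Cl)cc(OCOC)cc1OCOC | intermediate
7 | 3,5-bis(methoxymethoxy)benzyne (1,2-didehydro-3,5-bis(methoxymethoxy)benzene) | COCOC1=CC(OCOC)=CC#C1 | intermediate
8 | [2,4-bis(methoxymethoxy)-6-methylphenyl]magnesium bromide | COCOc1cc(C)c([Mg]Br)c(OCOC)c1 | intermediate
9 | methyl 2,4-bis(methoxymethoxy)-6-methylbenzoate | COCOc1cc(C)c(C(=O)OC)c(OCOC)c1 | intermediate
10 | methyl orsellinate (methyl 2,4-dihydroxy-6-methylbenzoate) | COC(=O)c1c(C)cc(O)cc1O | intermediate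
11 | orcinol (5-methylbenzene-1,3-diol) | Cc1cc(O)cc(O)c1 | starting material
12 | [(2,4-dihydroxy-6-methylphenyl)methylidene]dimethyliminium chloride | C[N+](C)=Cc1c(C)cc(O)cc1O.[Cl-] | intermediate
13 | 2,4-dihydroxy-6-methylbenzaldehyde | Cc1cc(O)cc(O)c1C=O | intermediate
14 | 2,4-bis(benzyloxy)-6-methylbenzaldehyde | Cc1cc(OCc2ccccc2)cc(OCc2ccccc2)c1C=O | intermediate
15 | 2,4-bis(benzyloxy)-6-methylbenzoic acid | Cc1cc(OCc2ccccc2)cc(OCc2ccccc2)c1C(=O)O | intermediate
16 | 2,4-bis(benzyloxy)-6-methylbenzoyl chloride | Cc1cc(OCc2ccccc2)cc(OCc2ccccc2)c1C(=O)Cl | intermediate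
17 | methyl 4-{[2,4-bis(benzyloxy)-6-methylbenzoyl]oxy}-2-hydroxy-6-methylbenzoate | COC(=O)c1c(C)cc(OC(=O)c2c(C)cc(OCc3ccccc3)cc2OCc2ccccc2)cc1O | intermediate
18 | methyl 4-[(2,4-dihydroxy-6-methylbenzoyl)oxy]-2-hydroxy-6-methylbenzoate | COC(=O)c1c(C)cc(OC(=O)c2c(C)cc(O)cc2O)cc1O | intermediate
19 | methyl 4-{[4-({2,4-bis(benzyloxy)-6-methylbenzoyl}oxy)-2-hydroxy-6-methylbenzoyl]oxy}-2-hydroxy-6-methylbenzoate | COC(=O)c1c(C)cc(OC(=O)c2c(C)cc(OC(=O)c3c(C)cc(OCc4ccccc4)cc3OCc3ccccc3)cc2O)cc1O | intermediate
20 | methyl 4-{[4-({2,4-dihydroxy-6-methylbenzoyl}oxy)-2-hydroxy-6-methylbenzoyl]oxy}-2-hydroxy-6-methylbenzoate (CNP0212402.0) | COC(=O)c1c(C)cc(OC(=O)c2c(C)cc(OC(=O)c3c(C)cc(O)cc3O)cc2O)cc1O | target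

**Totals**
Total step count: 11.
Longest linear sequence: 8 steps (11 → 13 → 14 → 15 → 16 → 17 → 18 → 19 → 20); the ring C branch (1 → 3 → 9 → 10) is 3 steps.

**Steps most likely to fail**

Step 2. Metalation may settle between the two acetal oxygens without funnelling to the chlorine-flanked site. Loss of metal chloride may stall once lithium has been exchanged for magnesium. The arylmagnesium may add to further aryne, or its acylation may be sluggish because two ortho groups crowd the carbon–magnesium bond. The fallback gives up the aryne and takes ring C from the orcinol series. It sets out from acid 15, which is methylated (MeI, K2CO3, DMF, rt) to methyl 2,4-bis(benzyloxy)-6-methylbenzoate F1. Hydrogenolysis (H2, Pd/C, EtOAc) removes both benzyl groups and the route is rejoined at 10.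

Step 10. Discrimination between the three phenols of 18 may be incomplete, or base-mediated acyl transfer may scramble the existing depside ester. The fallback builds the ring A–ring B unit with the ring B phenol masked and attaches ring C last. It sets out from aldehyde 13 and acid chloride 16.
- Acylation of the free 4-OH of 13 (Et3N, DMAP, CH2Cl2) gives 4-formyl-3-hydroxy-5-methylphenyl 2,4-bis(benzyloxy)-6-methylbenzoate F2.
- Benzylation of the remaining chelated phenol (BnBr, K2CO3, DMF) gives 3-(benzyloxy)-4-formyl-5-methylphenyl 2,4-bis(benzyloxy)-6-methylbenzoate F3.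
- Pinnick oxidation (NaClO2, NaH2PO4, 2-methyl-2-butene) gives 2-(benzyloxy)-4-{[2,4-bis(benzyloxy)-6-methylbenzoyl]oxy}-6-methylbenzoic acid F4.
- Oxalyl chloride with catalytic DMF gives 2-(benzyloxy)-4-{[2,4-bis(benzyloxy)-6-methylbenzoyl]oxy}-6-methylbenzoyl chloride F5.
- Acylation of the 4-OH of 10 (Et3N, DMAP) gives methyl 4-{[2-(benzyloxy)-4-({2,4-bis(benzyloxy)-6-methylbenzoyl}oxy)-6-methylbenzoyl]oxy}-2-hydroxy-6-methylbenzoate F6.
- Hydrogenolysis (H2, Pd/C, EtOAc/THF) of all three benzyl ethers rejoins the route at 20.

Step 7. The hydrogen chloride formed may cleave the ortho benzyl ether during chlorination, and the hindered, electron-rich acid chloride may hydrolyse on handling. The fallback avoids a discrete acid chloride. It sets out from acid 15 and phenol 10, which are stirred with trifluoroacetic anhydride in toluene at rt. The acid is activated in the flask as 2,4-bis(benzyloxy)-6-methylbenzoic trifluoroacetic anhydride F7, which acylates the free 4-OH of 10, and the route is rejoined at 17. The same condensation of 15 with 18 would serve for 19.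

**Further compounds**
F1 | step 2 | methyl 2,4-bis(benzyloxy)-6-methylbenzoate | COC(=O)c1c(C)cc(OCc2ccccc2)cc1OCc1ccccc1
F2 | step 10 | 4-formyl-3-hydroxy-5-methylphenyl 2,4-bis(benzyloxy)-6-methylbenzoate | Cc1cc(OC(=O)c2c(C)cc(OCc3ccccc3)cc2OCc2ccccc2)cc(O)c1C=O
F3 | step 10 | 3-(benzyloxy)-4-formyl-5-methylphenyl 2,4-bis(benzyloxy)-6-methylbenzoate | Cc1cc(OC(=O)c2c(C)cc(OCc3ccccc3)cc2OCc2ccccc2)cc(OCc2ccccc2)c1C=O
F4 | step 10 | 2-(benzyloxy)-4-{[2,4-bis(benzyloxy)-6-methylbenzoyl]oxy}-6-methylbenzoic acid | Cc1cc(OC(=O)c2c(C)cc(OCc3ccccc3)cc2OCc2ccccc2)cc(OCc2ccccc2)c1C(=O)O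
F5 | step 10 | 2-(benzyloxy)-4-{[2,4-bis(benzyloxy)-6-methylbenzoyl]oxy}-6-methylbenzoyl chloride | Cc1cc(OC(=O)c2c(C)cc(OCc3ccccc3)cc2OCc2ccccc2)cc(OCc2ccccc2)c1C(=O)Cl
F6 | step 10 | methyl 4-{[2-(benzyloxy)-4-({2,4-bis(benzyloxy)-6-methylbenzoyl}oxy)-6-methylbenzoyl]oxy}-2-hydroxy-6-methylbenzoate | COC(=O)c1c(C)cc(OC(=O)c2c(C)cc(OC(=O)c3c(C)cc(OCc4ccccc4)cc3OCc3ccccc3)cc2OCc2ccccc2)cc1O
F7 | step 7 | 2,4-bis(benzyloxy)-6-methylbenzoic trifluoroacetic anhydride | Cc1cc(OCc2ccccc2)cc(OCc2ccccc2)c1C(=O)OC(=O)C(F)(F)F
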